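**Strategy.** The ten-membered carbocycle (ring A, C1–C10, germacrane numbering) is opened at the C2–C3 bond, the bond between the (E)-C1=C2 alkene and the bis-allylic carbinol carbon C3. An intramolecular Nozaki–Hiyama–Kishi reaction forms this bond: the E-alkenyl iodide at C2 adds, through its chromium reagent, to the Z-enal carbonyl C3, closing ring A and creating the C3 stereocentre in one operation. The feature exploited is the C1=C2–C3(O)–C4=C5 array; the cis-fused lactone (ring B, C6/C7) and the Z-C4=C5 bond act as turn elements. The precursor is the fully functionalised α-methylene lactone 27 carrying both arms, assembled by a syn aldol of ketone 8 with aldehyde 14.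

Key step: step 18

Remark: germacrane numbering is used throughout (C1–C10 ring A, C11/C12/C13 lactone α-carbon, carbonyl and methylene, C14 and C15 the methyls on C10 and C4). The CIP label at C7 switches between S and R with the group on O8 although the centre is never inverted. (S)-2-Methylglycidol, angelic acid and (−)-Ipc2BOTf (from (−)-Ipc2BH and TfOH) are assumed to be available.

Step 1
Reactants: 1 prop-2-yn-1-ol
Product: 2 (Z)-3-iodo-2-methylprop-2-en-1-ol
Conditions: MeMgBr (3 equiv), CuI (10 mol%), THF, −10 °C to rt; then I2, −78 to 0 °C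
Reagents that add atoms: methylmagnesium bromide C[Mg]Br; iodine [I][I]
Why: Copper-catalysed anti-carbomagnesiation of the propargylic alkoxide puts the methyl group on the internal carbon (C4) and magnesium on the terminal carbon cis to CH2O (chelate), and iodinolysis with retention should give the Z-iodoalkene that becomes the Z-C4=C5 bond.

Step 2
Reactants: 2 (Z)-3-iodo-2-methylprop-2-en-1-ol
Product: 3 (Z)-tert-butyl[(3-iodo-2-methylprop-2-en-1-yl)oxy]diphenylsilane
Conditions: TBDPSCl, imidazole, DMF, rt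
Reagents that add atoms: tert-butylchlorodiphenylsilane CC(C)(C)[Si](Cl)(c1ccccc1)c1ccccc1
Why: Standard silylation of a primary alcohol; the bulky silyl ether should survive to step 16 and suppress a 1,4 O-to-C silyl shift in the derived alkenyllithium.

Step 3
Reactants: 4 methyl 4-chloro-4-oxobutanoate; 5 N,O-dimethylhydroxylamine hydrochloride
Product: 6 methyl 4-[methoxy(methyl)amino]-4-oxobutanoate
Conditions: Et3N, CH2Cl2, 0 °C
Reagents that add atoms: none
Why: N-Acylation of the hydroxylamine by the acid chloride gives the Weinreb amide, which supplies C6, C7, C11 and C12.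

Step 4
Reactants: 3 (Z)-tert-butyl[(3-iodo-2-methylprop-2-en-1-yl)oxy]diphenylsilane; 6 methyl 4-[methoxy(methyl)amino]-4-oxobutanoate
Product: 8 methyl (5Z)-7-(tert-butyldiphenylsilyloxy)-6-methyl-4-oxohept-5-enoate, via Z-alkenyllithium 7 (not isolated)
Conditions: t-BuLi (2 equiv), Et2O, −78 °C; then 6, −78 °C
Reagents that add atoms: none
Why: Iodine–lithium exchange with retention of alkene geometry followed by Weinreb ketone synthesis; the chelated tetrahedral intermediate prevents over-addition and the amide should react before the methyl ester at −78 °C.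

Step 5
Reactants: 9 (S)-2-methylglycidol
Product: 10 (R)-2-methylpent-4-ene-1,2-diol
Conditions: CH2=CHMgBr (3 equiv), CuI (10 mol%), THF, −30 to 0 °C
Reagents that add atoms: vinylmagnesium bromide C=C[Mg]Br
Why: Copper-catalysed Grignard opening of the epoxide at its unsubstituted CH2 (SN2) leaves the chiral-pool quaternary centre, the future C10, untouched.

Step 6
Reactants: 10 (R)-2-methylpent-4-ene-1,2-diol
Product: 11 (R)-2-methyl-1,2-bis(triethylsilyloxy)pent-4-ene
Conditions: TESOTf (2.5 equiv), 2,6-lutidine, CH2Cl2, −78 to 0 °C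
Reagents that add atoms: triethylsilyl triflate CC[Si](CC)(CC)OS(=O)(=O)C(F)(F)F
Why: Silylation with the silyl triflate protects both the primary and the hindered tertiary hydroxyl.

Step 7
Reactants: 11 (R)-2-methyl-1,2-bis(triethylsilyloxy)pent-4-ene
Product: 12 (R)-2-methyl-2-(triethylsilyloxy)pent-4-enal
Conditions: (COCl)2, DMSO, CH2Cl2, −78 to −30 °C; then Et3N
Reagents that add atoms: none
Why: Swern oxidation applied directly to the silyl ether: the primary triethylsilyl ether is cleaved and oxidised under the activated-DMSO conditions while the tertiary silyl ether is inert.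

Step 8
Reactants: 12 (R)-2-methyl-2-(triethylsilyloxy)pent-4-enal
Product: 13 (3R,1E)-1-iodo-3-methyl-3-(triethylsilyloxy)hexa-1,5-diene
Conditions: CrCl2 (6 equiv), CHI3 (2 equiv), THF/dioxane, 0 °C to rt
Reagents that add atoms: iodoform IC(I)I
Why: Takai olefination; the geminal dichromium reagent adds to the hindered aldehyde and eliminates to the E-iodoalkene, which becomes E-C1=C2.

Step 9
Reactants: 13 (3R,1E)-1-iodo-3-methyl-3-(triethylsilyloxy)hexa-1,5-diene
Product: 14 (3R,4E)-5-iodo-3-methyl-3-(triethylsilyloxy)pent-4-enal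
Conditions: OsO4 (2 mol%), NaIO4, 2,6-lutidine, dioxane/H2O, rt
Reagents that add atoms: osmium tetroxide O=[Os](=O)(=O)=O; sodium periodate [Na+].[O-][I](=O)(=O)=O
Why: Lemieux–Johnson cleavage; osmylation should occur at the unhindered monosubstituted alkene and not at the electron-poor iodoalkene next to the quaternary centre.

Step 10
Reactants: 8 methyl (5Z)-7-(tert-butyldiphenylsilyloxy)-6-methyl-4-oxohept-5-enoate; 14 (3R,4E)-5-iodo-3-methyl-3-(triethylsilyloxy)pent-4-enal
Product: 16 methyl (3S,4R,6R,7E)-3-[(2Z)-4-(tert-butyldiphenylsilyloxy)-3-methylbut-2-enoyl]-4-hydroxy-8-iodo-6-methyl-6-(triethylsilyloxy)oct-7-enoate, via boron enolate 15 (not isolated)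
Conditions: (−)-Ipc2BOTf, i-Pr2NEt, CH2Cl2, −78 °C; then 14, −78 to −20 °C; H2O2, MeOH, pH 7 buffer, 0 °C
Reagents that add atoms: none
Why: Paterson aldol: the Z-enol diisopinocampheylborinate formed at C7 reacts through a Zimmerman–Traxler chair to give the 7,8-syn adduct, and the isopinocampheyl ligands should direct attack to the si face of 14, setting C7 (S) and C8 (R) under reagent control.

Step 11
Reactants: 16 syn-aldol adduct
Product: 17 methyl (3S,4R,6R,7E)-3-[(2Z)-4-(tert-butyldiphenylsilyloxy)-3-methylbut-2-enoyl]-8-iodo-6-methyl-4,6-bis(triethylsilyloxy)oct-7-enoate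
Conditions: TESOTf, 2,6-lutidine, CH2Cl2, −78 °C
Reagents that add atoms: triethylsilyl triflate CC[Si](CC)(CC)OS(=O)(=O)C(F)(F)F
Why: Silylation of the β-hydroxy ketone under non-eliminating conditions blocks O8, so that only O6 can later lactonise.

Step 12
Reactants: 17 bis(triethylsilyl) enone
Product: 19 (4R,5R)-5-[(1Z)-3-(tert-butyldiphenylsilyloxy)-2-methylprop-1-en-1-yl]-4-[(1R,3R,4E)-5-iodo-3-methyl-1,3-bis(triethylsilyloxy)pent-4-en-1-yl]oxolan-2-one, via hydroxy ester 18 (not isolated)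
Conditions: LiBH(s-Bu)3, THF, −78 °C; AcOH quench at −78 °C; then PPTS (cat.), toluene, 50 °C
Reagents that add atoms: none
Why: Felkin–Anh 1,2-reduction of the β,β-disubstituted enone by the bulky hydride, anti to C8, should give the 6R alcohol (O6 anti to C11 and to O8), and acid-catalysed lactonisation of the γ-hydroxy ester then closes the cis-fused ring B.

Step 13
Reactants: 19 cis-lactone
Product: 22 (4R,5R)-5-[(1Z)-3-(tert-butyldiphenylsilyloxy)-2-methylprop-1-en-1-yl]-4-[(1R,3R,4E)-5-iodo-3-methyl-1,3-bis(triethylsilyloxy)pent-4-en-1-yl]-3-methylideneoxolan-2-one, via Mannich base 20 (not isolated), via ammonium iodide 21 (not isolated)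
Conditions: LiN(i-Pr)2, THF, −78 °C; CH2=NMe2+ I−, −78 °C to rt; then MeI, MeOH, rt; then aq. NaHCO3, CH2Cl2, rt
Reagents that add atoms: Eschenmoser's salt C=[N+](C)C.[I-]
Why: α-Methylenation of the lactone by Mannich reaction of its lithium enolate with Eschenmoser's salt (anti to the C7 substituent), N-methylation and base-induced β-elimination of trimethylamine; the transient C11 centre is destroyed.

Step 14
Reactants: 22 α-methylene lactone bis(triethylsilyl) ether
Product: 23 (4S,5R)-5-[(1Z)-3-(tert-butyldiphenylsilyloxy)-2-methylprop-1-en-1-yl]-4-[(1R,3R,4E)-1,3-dihydroxy-5-iodo-3-methylpent-4-en-1-yl]-3-methylideneoxolan-2-one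
Conditions: HF·pyridine, pyridine, THF, 0 °C
Reagents that add atoms: none
Why: Buffered fluoride desilylation should remove both triethylsilyl ethers while the primary tert-butyldiphenylsilyl ether, far less labile, stays in place.

Step 15
Reactants: 23 C8,C10-diol; 24 angelic acid [(Z)-2-methylbut-2-enoic acid]
Product: 25 (1R,3R,4E)-1-{(2R,3S)-2-[(1Z)-3-(tert-butyldiphenylsilyloxy)-2-methylprop-1-en-1-yl]-4-methylidene-5-oxooxolan-3-yl}-3-hydroxy-5-iodo-3-methylpent-4-en-1-yl (2Z)-2-methylbut-2-enoate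
Conditions: 24, 2,4,6-trichlorobenzoyl chloride, Et3N, toluene, rt; then 23, toluene, 75 °C
Reagents that add atoms: none
Why: Yamaguchi-type mixed-anhydride esterification acylates the secondary C8 hydroxyl while the tertiary C10 hydroxyl stays free, and omitting DMAP should prevent isomerisation of the angelate to the tiglate.

Step 16
Reactants: 25 angelate silyl ether
Product: 26 (1R,3R,4E)-3-hydroxy-1-{(2R,3S)-2-[(1Z)-3-hydroxy-2-methylprop-1-en-1-yl]-4-methylidene-5-oxooxolan-3-yl}-5-iodo-3-methylpent-4-en-1-yl (2Z)-2-methylbut-2-enoate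
Conditions: HF·pyridine (excess), THF, 0 °C to rt
Reagents that add atoms: none
Why: Non-basic fluoride cleavage of the primary silyl ether frees the C3 hydroxyl without acyl migration or conjugate addition to the α-methylene lactone.

Step 17
Reactants: 26 primary allylic alcohol
Product: 27 (1R,3R,4E)-3-hydroxy-5-iodo-3-methyl-1-{(2R,3S)-4-methylidene-2-[(1Z)-2-methyl-3-oxoprop-1-en-1-yl]-5-oxooxolan-3-yl}pent-4-en-1-yl (2Z)-2-methylbut-2-enoate
Conditions: Dess–Martin periodinane, NaHCO3, CH2Cl2, 0 °C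
Reagents that add atoms: none
Why: Buffered Dess–Martin oxidation converts the primary allylic alcohol into the Z-enal without Z/E isomerisation; the tertiary C10 alcohol cannot be oxidised.

Step 18
Reactants: 27 Z-enal E-iodoalkene (cyclisation precursor)
Product: 29 (3R,6R,7S,8R,10R,1E,4Z)-3,10-dihydroxy-8-[(2Z)-2-methylbut-2-enoyloxy]germacra-1,4,11(13)-trien-12,6-olide, via alkenylchromium 28 (not isolated)
Conditions: CrCl2 (10 equiv), NiCl2 (2 mol% of CrCl2), degassed DMSO/THF, slow addition of 27 to 0.002 M, rt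
Reagents that add atoms: none
Why: Nozaki–Hiyama–Kishi reaction: CrCl2 reduces NiCl2 to zerovalent nickel, which inserts into the C2–I bond, and transmetallation to trivalent chromium gives the E-alkenylchromium 28 with retention of geometry, which adds to the C3 formyl carbon. The closest known reaction type is the NHK macrocyclisation of iodoalkenyl aldehydes to medium and large carbocyclic allylic alcohols. Ring A is closed in the 10-exo-trig mode, the carbonyl oxygen staying outside the ring as the chromium alkoxide. The new C3 stereocentre is set under substrate control: the cis-fused lactone (ring B) and the Z-C4=C5 bond hold the s-trans enal so that the C7 arm should deliver C2 to the re face of the formyl group, which corresponds to 3R. The step needs chemoselectivity for the aldehyde over the lactone, the angelate and the α-methylene acceptor, which alkenylchromium reagents provide, and it tolerates the free tertiary C10 hydroxyl. Cyclisation over oligomerisation is secured by slow addition at high dilution and by the two turn elements (ring B and the Z-alkene) that bring C2 and C3 together.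

Step 19
Reactants: 29 ring-closed C3,C10-diol
Product: 30 (3R,6R,7S,8R,10R,1E,4Z)-3-acetoxy-10-hydroxy-8-[(2Z)-2-methylbut-2-enoyloxy]germacra-1,4,11(13)-trien-12,6-olide
Conditions: Ac2O, pyridine, DMAP (cat.), CH2Cl2, 0 °C
Reagents that add atoms: acetic anhydride CC(=O)OC(C)=O
Why: Acetylation of the secondary bis-allylic C3 hydroxyl; the tertiary C10 hydroxyl should not react under these mild conditions.

**Compound list**

1 | prop-2-yn-1-ol | C#CCO | starting material
2 | (Z)-3-iodo-2-methylprop-2-en-1-ol | OC/C(C)=C\I | intermediate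
3 | (Z)-tert-butyl[(3-iodo-2-methylprop-2-en-1-yl)oxy]diphenylsilane | CC(C)(C)[Si](OC/C(C)=C\I)(c1ccccc1)c1ccccc1 | intermediate
4 | methyl 4-chloro-4-oxobutanoate | COC(=O)CCC(Cl)=O | starting material
5 | N,O-dimethylhydroxylamine hydrochloride | CNOC.Cl | starting material
6 | methyl 4-[methoxy(methyl)amino]-4-oxobutanoate | COC(=O)CCC(=O)N(C)OC | intermediate
7 | Z-alkenyllithium from 3 | CC(C)(C)[Si](OC/C(C)=C\[Li])(c1ccccc1)c1ccccc1 | intermediate
8 | methyl (5Z)-7-(tert-butyldiphenylsilyloxy)-6-methyl-4-oxohept-5-enoate | COC(=O)CCC(=O)/C=C(/C)CO[Si](c1ccccc1)(c1ccccc1)C(C)(C)C | intermediate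
9 | (S)-2-methylglycidol, (S)-(2-methyloxiran-2-yl)methanol | OC[C@]1(C)OC1 | starting material
10 | (R)-2-methylpent-4-ene-1,2-diol | OC[C@](C)(O)CC=C | intermediate
11 | (R)-2-methyl-1,2-bis(triethylsilyloxy)pent-4-ene | CC[Si](CC)(CC)OC[C@](C)(O[Si](CC)(CC)CC)CC=C | intermediate
12 | (R)-2-methyl-2-(triethylsilyloxy)pent-4-enal | O=C[C@](C)(O[Si](CC)(CC)CC)CC=C | intermediate
13 | (3R,1E)-1-iodo-3-methyl-3-(triethylsilyloxy)hexa-1,5-diene | I/C=C/[C@](C)(O[Si](CC)(CC)CC)CC=C | intermediate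
14 | (3R,4E)-5-iodo-3-methyl-3-(triethylsilyloxy)pent-4-enal | I/C=C/[C@](C)(O[Si](CC)(CC)CC)CC=O | intermediate
15 | Z-enol diisopinocampheylborinate of 8 | COC(=O)C/C=C(OB([C@@H]1C[C@@H]2C[C@H]([C@H]1C)C2(C)C)[C@@H]1C[C@@H]2C[C@H]([C@H]1C)C2(C)C)/C=C(/C)CO[Si](c1ccccc1)(c1ccccc1)C(C)(C)C | intermediate
16 | syn-aldol adduct (7S,8R,10R), methyl (3S,4R,6R,7E)-3-[(2Z)-4-(tert-butyldiphenylsilyloxy)-3-methylbut-2-enoyl]-4-hydroxy-8-iodo-6-methyl-6-(triethylsilyloxy)oct-7-enoate | I/C=C/[C@](C)(O[Si](CC)(CC)CC)C[C@@H](O)[C@H](CC(=O)OC)C(=O)/C=C(/C)CO[Si](c1ccccc1)(c1ccccc1)C(C)(C)C | intermediate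
17 | bis(triethylsilyl) enone (7S,8R,10R), the 4,6-bis(triethylsilyloxy) analogue of 16 | I/C=C/[C@](C)(O[Si](CC)(CC)CC)C[C@@H](O[Si](CC)(CC)CC)[C@H](CC(=O)OC)C(=O)/C=C(/C)CO[Si](c1ccccc1)(c1ccccc1)C(C)(C)C | intermediate
18 | hydroxy ester (6R,7R,8R,10R), methyl (3R,4R,6R,7E)-3-[(1R,2Z)-4-(tert-butyldiphenylsilyloxy)-1-hydroxy-3-methylbut-2-en-1-yl]-8-iodo-6-methyl-4,6-bis(triethylsilyloxy)oct-7-enoate | I/C=C/[C@](C)(O[Si](CC)(CC)CC)C[C@@H](O[Si](CC)(CC)CC)[C@H](CC(=O)OC)[C@H](O)/C=C(/C)CO[Si](c1ccccc1)(c1ccccc1)C(C)(C)C | intermediate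
19 | cis-lactone (6R,7R,8R,10R), (4R,5R)-5-[(1Z)-3-(tert-butyldiphenylsilyloxy)-2-methylprop-1-en-1-yl]-4-[(1R,3R,4E)-5-iodo-3-methyl-1,3-bis(triethylsilyloxy)pent-4-en-1-yl]oxolan-2-one | C1C(=O)O[C@H](/C=C(/C)CO[Si](c2ccccc2)(c2ccccc2)C(C)(C)C)[C@@H]1[C@@H](C[C@@](/C=C/I)(C)O[Si](CC)(CC)CC)O[Si](CC)(CC)CC | intermediate
20 | Mannich base, (3S,4R,5R)-3-[(dimethylamino)methyl] derivative of 19 | CN(C)C[C@H]1C(=O)O[C@H](/C=C(/C)CO[Si](c2ccccc2)(c2ccccc2)C(C)(C)C)[C@@H]1[C@@H](C[C@@](/C=C/I)(C)O[Si](CC)(CC)CC)O[Si](CC)(CC)CC | intermediate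
21 | trimethylammonium iodide of 20 | C[N+](C)(C)C[C@H]1C(=O)O[C@H](/C=C(/C)CO[Si](c2ccccc2)(c2ccccc2)C(C)(C)C)[C@@H]1[C@@H](C[C@@](/C=C/I)(C)O[Si](CC)(CC)CC)O[Si](CC)(CC)CC.[I-] | intermediate
22 | α-methylene lactone (6R,7R,8R,10R), 3-methylidene derivative of 19 | C=C1C(=O)O[C@H](/C=C(/C)CO[Si](c2ccccc2)(c2ccccc2)C(C)(C)C)[C@@H]1[C@@H](C[C@@](/C=C/I)(C)O[Si](CC)(CC)CC)O[Si](CC)(CC)CC | intermediate
23 | C8,C10-diol (6R,7S,8R,10R), (4S,5R)-5-[(1Z)-3-(tert-butyldiphenylsilyloxy)-2-methylprop-1-en-1-yl]-4-[(1R,3R,4E)-1,3-dihydroxy-5-iodo-3-methylpent-4-en-1-yl]-3-methylideneoxolan-2-one | C=C1C(=O)O[C@H](/C=C(/C)CO[Si](c2ccccc2)(c2ccccc2)C(C)(C)C)[C@@H]1[C@@H](C[C@@](/C=C/I)(C)O)O | intermediate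
24 | angelic acid, (Z)-2-methylbut-2-enoic acid | C/C=C(/C)C(=O)O | starting material
25 | C8 angelate, C3 silyl ether (6R,7S,8R,10R) | C=C1C(=O)O[C@H](/C=C(/C)CO[Si](c2ccccc2)(c2ccccc2)C(C)(C)C)[C@@H]1[C@@H](C[C@@](/C=C/I)(C)O)OC(=O)/C(C)=C\C | intermediate
26 | C8 angelate, C3 primary alcohol (6R,7S,8R,10R) | C=C1C(=O)O[C@H](/C=C(/C)CO)[C@@H]1[C@@H](C[C@@](/C=C/I)(C)O)OC(=O)/C(C)=C\C | intermediate
27 | cyclisation precursor (6R,7S,8R,10R): Z-enal at C3, E-iodoalkene at C2 | C=C1C(=O)O[C@H](/C=C(/C)C=O)[C@@H]1[C@@H](C[C@@](/C=C/I)(C)O)OC(=O)/C(C)=C\C | intermediate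
28 | E-alkenylchromium dichloride (trivalent chromium) from 27 | C=C1C(=O)O[C@H](/C=C(/C)C=O)[C@@H]1[C@@H](C[C@@](/C=C/[Cr](Cl)Cl)(C)O)OC(=O)/C(C)=C\C | intermediate
29 | (3R,6R,7S,8R,10R,1E,4Z)-3,10-dihydroxy-8-[(2Z)-2-methylbut-2-enoyloxy]germacra-1,4,11(13)-trien-12,6-olide | C=C1C(=O)O[C@@H]2/C=C(/C)[C@H](O)/C=C/[C@](C)(O)C[C@@H](OC(=O)/C(C)=C\C)[C@H]12 | intermediate
30 | CNP0181631.1, (3R,6R,7S,8R,10R,1E,4Z)-3-acetoxy-10-hydroxy-8-[(2Z)-2-methylbut-2-enoyloxy]germacra-1,4,11(13)-trien-12,6-olide | C=C1C(=O)O[C@@H]2/C=C(/C)[C@H](OC(C)=O)/C=C/[C@](C)(O)C[C@@H](OC(=O)/C(C)=C\C)[C@H]12 | target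

**Step count and risks**

Total: 19 steps. Longest linear sequence: 15 steps (steps 5–19, from 9). Ketone 8 is made in a four-step branch (steps 1–4).

Steps most likely to fail:

1. Step 18 (ring closure). The alkenylchromium may add to the wrong face of the formyl group, giving mainly the C3 epimer, and intermolecular coupling may compete. Fallback, from 27 back to 29: the closure is run as planned and the C3-epimeric alcohol (3S,6R,7S,8R,10R)-3-epi-29 F1, alone or mixed with 29, is oxidised with Dess–Martin periodinane to the cross-conjugated 3-oxo dienone F2. This ketone is reduced under reagent control by Corey–Bakshi–Shibata reduction ((S)-2-methyl-CBS-oxazaborolidine, catecholborane, toluene, −78 °C). With the trisubstituted C4 alkenyl group as the large substituent, this should deliver the 3R alcohol 29.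

2. Step 10 (aldol). Control of the aldehyde face by the boron ligands may be insufficient, or the new C8 hydroxyl may lactonise onto the methyl ester before it is silylated. Fallback, from 14 back to 19, using auxiliary control and a tert-butyl ester:
 - (S)-4-Benzyl-3-(4-tert-butoxy-4-oxobutanoyl)oxazolidin-2-one F3 is made from (S)-4-benzyloxazolidin-2-one and mono-tert-butyl succinate via the pivaloyl mixed anhydride.
 - Its dibutylboron enolate (Bu2BOTf, i-Pr2NEt) reacts with 14 in an Evans syn-aldol to give the (7S,8R,10R) imide adduct F4.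
 - Me3Al and MeNHOMe·HCl convert F4 into the Weinreb amide F5, which is silylated (TESOTf, 2,6-lutidine) to the bis(triethylsilyl) Weinreb amide F6.
 - Alkenyllithium 7 adds at −78 °C to give the tert-butyl ester enone F7.
 - Reduction as in step 12 gives the hydroxy tert-butyl ester F8, which is lactonised with catalytic camphorsulfonic acid in toluene (loss of tert-butanol) to 19.

3. Step 12 (reduction and lactonisation). Hydride may be delivered to the wrong face of the C6 ketone if Felkin–Anh control is insufficient. Fallback, from 17 back to 19: the reduction is quenched cold and the hydroxy esters are separated. The 6R isomer 18 is lactonised as planned. The 6S epimer, 6-epi-18 F9, is saponified with Me3SnOH in 1,2-dichloroethane to the 6-epi hydroxy acid F10. F10 is closed by Mitsunobu lactonisation (PPh3, DIAD, THF, 0 °C), in which the carboxylate displaces the activated C6 hydroxyl with inversion, so both epimers converge on 19.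

**Further compounds**

F1 | step 18 | (3S,6R,7S,8R,10R,1E,4Z)-3,10-dihydroxy-8-[(2Z)-2-methylbut-2-enoyloxy]germacra-1,4,11(13)-trien-12,6-olide (3-epi-29) | C=C1C(=O)O[C@@H]2/C=C(/C)[C@@H](O)/C=C/[C@](C)(O)C[C@@H](OC(=O)/C(C)=C\C)[C@H]12
F2 | step 18 | (6R,7S,8R,10R,1E,4Z)-10-hydroxy-8-[(2Z)-2-methylbut-2-enoyloxy]-3-oxogermacra-1,4,11(13)-trien-12,6-olide | C=C1C(=O)O[C@@H]2/C=C(/C)C(=O)/C=C/[C@](C)(O)C[C@@H](OC(=O)/C(C)=C\C)[C@H]12
F3 | step 10 | (S)-4-benzyl-3-(4-tert-butoxy-4-oxobutanoyl)oxazolidin-2-one | CC(C)(C)OC(=O)CCC(=O)N1[C@@H](Cc2ccccc2)COC1=O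
F4 | step 10 | (S)-4-benzyl-3-[(2S,3R,5R,6E)-2-(2-tert-butoxy-2-oxoethyl)-3-hydroxy-7-iodo-5-methyl-5-(triethylsilyloxy)hept-6-enoyl]oxazolidin-2-one | I/C=C/[C@](C)(O[Si](CC)(CC)CC)C[C@@H](O)[C@H](CC(=O)OC(C)(C)C)C(=O)N1[C@@H](Cc2ccccc2)COC1=O
F5 | step 10 | tert-butyl (3S,4R,6R,7E)-4-hydroxy-8-iodo-3-[methoxy(methyl)carbamoyl]-6-methyl-6-(triethylsilyloxy)oct-7-enoate | I/C=C/[C@](C)(O[Si](CC)(CC)CC)C[C@@H](O)[C@H](CC(=O)OC(C)(C)C)C(=O)N(C)OC
F6 | step 10 | tert-butyl (3S,4R,6R,7E)-8-iodo-3-[methoxy(methyl)carbamoyl]-6-methyl-4,6-bis(triethylsilyloxy)oct-7-enoate | I/C=C/[C@](C)(O[Si](CC)(CC)CC)C[C@@H](O[Si](CC)(CC)CC)[C@H](CC(=O)OC(C)(C)C)C(=O)N(C)OC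
F7 | step 10 | tert-butyl (3S,4R,6R,7E)-3-[(2Z)-4-(tert-butyldiphenylsilyloxy)-3-methylbut-2-enoyl]-8-iodo-6-methyl-4,6-bis(triethylsilyloxy)oct-7-enoate | I/C=C/[C@](C)(O[Si](CC)(CC)CC)C[C@@H](O[Si](CC)(CC)CC)[C@H](CC(=O)OC(C)(C)C)C(=O)/C=C(/C)CO[Si](c1ccccc1)(c1ccccc1)C(C)(C)C
F8 | step 10 | tert-butyl (3R,4R,6R,7E)-3-[(1R,2Z)-4-(tert-butyldiphenylsilyloxy)-1-hydroxy-3-methylbut-2-en-1-yl]-8-iodo-6-methyl-4,6-bis(triethylsilyloxy)oct-7-enoate | I/C=C/[C@](C)(O[Si](CC)(CC)CC)C[C@@H](O[Si](CC)(CC)CC)[C@H](CC(=O)OC(C)(C)C)[C@H](O)/C=C(/C)CO[Si](c1ccccc1)(c1ccccc1)C(C)(C)C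
F9 | step 12 | 6-epi-18, methyl (3R,4R,6R,7E)-3-[(1S,2Z)-4-(tert-butyldiphenylsilyloxy)-1-hydroxy-3-methylbut-2-en-1-yl]-8-iodo-6-methyl-4,6-bis(triethylsilyloxy)oct-7-enoate | I/C=C/[C@](C)(O[Si](CC)(CC)CC)C[C@@H](O[Si](CC)(CC)CC)[C@H](CC(=O)OC)[C@@H](O)/C=C(/C)CO[Si](c1ccccc1)(c1ccccc1)C(C)(C)C
F10 | step 12 | (3R,4R,6R,7E)-3-[(1S,2Z)-4-(tert-butyldiphenylsilyloxy)-1-hydroxy-3-methylbut-2-en-1-yl]-8-iodo-6-methyl-4,6-bis(triethylsilyloxy)oct-7-enoic acid | I/C=C/[C@](C)(O[Si](CC)(CC)CC)C[C@@H](O[Si](CC)(CC)CC)[C@H](CC(=O)O)[C@@H](O)/C=C(/C)CO[Si](c1ccccc1)(c1ccccc1)C(C)(C)C
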